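## Analysis of the target

Pervilleanone is an isoflavanone: ring A is fused to the pyranone ring C (a chroman-4-one), and C3 of ring C carries the pentasubstituted ring B. C3 is the only stereocentre and is R, so there is no neighbouring centre to relay from and its configuration has to come from a reagent or catalyst. The C3–H bond lies between the C4 carbonyl and ring B, so it enolises easily: base racemises it quickly, acid more slowly, and oxidants lead on to the isoflavone. The 2'-hydroxyl is within reach of C4=O, so strong acid can close a hemiketal and dehydrate it to a pterocarpene. The 2-methylbut-3-en-2-yl group at C5' rules out hydrogenation, hydrogenolysis and strongly acidic steps. Ring B also needs its substituents in a fixed order, with the free hydroxyl at C2' para to the tert-allyl group and two methyl ethers between them. The difficulty is therefore to close ring C and create C3 late, catalytically and under conditions mild enough for the new centre to survive. The feature used is that C3 is benzylic to ring B and C2' carries a free hydroxyl: the unit C3=C1'–C2'=O can exist as an ortho-quinone methide, an enone whose conjugate addition at C3 restores the aromaticity of ring B, and the C4 carbon of ring A sits five atoms away through O1 and C2.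

## Retrosynthetic reasoning

**19 to 18.** Only the O7–Si bond is cut. O7 must be masked during ring closure, because a free phenoxide para to the formyl group would make the aldehyde a vinylogous carboxylate and stop carbene addition. A triisopropylsilyl ether is chosen over a smaller silyl group because aryl silyl ethers para to a carbonyl are easily lost to carbonate bases, which the ring closure uses. The forward step must free O7 without exposing C3 to base or strong acid.

**18 to 16 through 17.** Ring C is opened at C3–C4. This is the one ring bond whose formation creates the stereocentre in the bond-forming event itself; cutting at O1–C2, O1–C8a or C4–C4a would close the ring but leave C3 to be set separately. C4 becomes the formyl carbon of ring A, turned into an acyl anion equivalent by a chiral triazolylidene, and C3 becomes the exocyclic carbon of the ortho-quinone methide 17. No extra electron-withdrawing group is needed on the acceptor, because the 2'-oxygen of the target provides it. Intermediate 17 is too reactive to store, so it is released from the benzylic sulfone 16 by base. The forward reaction must form 17 in the presence of the catalyst-bound acyl anion, close the six-membered ring faster than 17 tautomerises, and choose one face of C3.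

**16 to 8, 13 and 14.** The C3–C1' and C3–S bonds are cut together. C3 then comes from the aliphatic aldehyde carbon of 13, ring B from the phenol 8 through its only free position ortho to the hydroxyl, and the leaving group from the sulfinate 14. The condensation passes through the benzylic alcohol 15 and joins both halves of the molecule in one operation without any protecting group on the 2'-oxygen. The forward step must distinguish the aliphatic aldehyde of 13 from its aryl aldehyde and must stop at mono-arylation.

**13 back to 9.** The aldehyde carbon of the two-carbon arm is traced to the terminal alkene of the allyl ether 11 (ozonolysis through 12). Compound 11 is traced to the phenol 10 by an O2–C bond formed under Mitsunobu conditions, and 10 to 9 by regioselective silylation at O4. The allyl/ozonolysis sequence is preferred to a direct O-alkylation of 10 with a masked two-carbon halide, which would need hot carbonate and would endanger the silyl ether.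

**8 back to 1 and 2.** The phenol 8 comes from its methoxymethyl ether 7, and 7 from the phenol 6 by O-methylation at what becomes O4'. The quaternary C5'–C bond of 6 is cut by a retro-Claisen step (through the dienone 5) to the prenyl ether 4. The rearrangement delivers the allyl unit from oxygen to its own ortho carbon, so the tert-allyl group ends up next to the oxygen that is then methylated and para to the oxygen that stays free. Compound 4 is the protected form of 3, the mono-prenyl ether of the symmetric diol 1 made with 2. The methoxymethyl group is there only to keep the two oxygens of 1 distinct.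

## Alternatives that were turned down

Alternative 1: Ring C is cut at three bonds, O1–C8a, C4–C4a and O1–C2, giving a ring A aryne precursor, the silyl triflate A3, and the ring B methoxyacrylic acid A2.
- Forward step: fluoride releases the aryne from A3 and the carboxylate of A2 adds through oxygen at C8a. The aryl anion at C4a attacks the carboxyl carbon, and the four-membered intermediate opens to an ortho-acyl phenoxide. This phenoxide adds to C2, the methoxy group leaves, and the product is the isoflavone A1.
- For it: high convergence, three bonds in one flask, and intermediates with no configurationally labile centre. On these points it is stronger than the chosen route.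
- Against it: A1 is trigonal at C3, so the stereocentre is not addressed. An enantioselective reduction of C2=C3 would have to spare the terminal alkene. The chlorine at C5 is there only to steer the aryne addition and would have to be removed reductively, again in the presence of the alkene. Two acetal protecting groups would have to be removed under acid next to the finished C3 and the 2'-hydroxy ketone.
- Comparison: the chosen route sets C3 in the ring-forming step and carries no atom that must later be deleted.

Alternative 2: The C5'–C and C4'–O bonds of ring B are cut, leading back to the silylated bromoguaiacol A5.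
- Forward step: a hindered lithium amide removes the proton between the methoxy group and bromine of A5. Loss of bromide gives the C4'–C5' aryne, and prenylmagnesium chloride A6 adds through its substituted carbon at C5'. The arylmagnesium at C4' is then oxidised through a borate to give the phenol A4.
- For it: two bonds in one operation and a two-step access to a compound equivalent to 6. This is shorter than steps 1 to 3 and avoids both the statistical mono-alkylation and the hot rearrangement. On step economy for ring B it is stronger.
- Against it: it is a ring B tactic only and says nothing about ring C or C3. Its regiochemistry rests on three separate selectivities (site of deprotonation, site of addition to the aryne, and attack through the hindered end of the allyl metal), each of which can leak. A4 still needs methylation and a protecting-group exchange.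
- Comparison: the Claisen route fixes the position of the tert-allyl group intramolecularly, and the chosen strategy spends its risk on the stereocentre. Alternative 2 could replace steps 1 to 3 but could not replace the key step.

Alternative 3: The C2–C3 bond is cut, leading to the diazo deoxybenzoin A8.
- Forward step: the diazo compound A8 is decomposed by Rh2(S-PTTL)4 A9 (a carboxylate of divalent rhodium). The resulting carbene at C3 inserts into a C–H bond of the ortho-methoxy group of ring A to give the bis-silyl ether A7.
- For it: C2 comes from a plain methyl ether, the stereocentre is set in the ring-forming event, and the medium is neutral. On freedom from base it is stronger than the chosen route.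
- Against it: the methoxy oxygen can reach the carbene through a five-membered oxonium ylide, which is usually faster than a six-membered insertion into a primary C–H bond. A methyl shift from that ylide would give a 2-aryl-2-methylbenzofuranone instead of ring C. The terminal alkene is a cyclopropanation site. A8 needs a deoxybenzoin and a diazo transfer in linear sequence, and two silyl ethers must be removed at the end.
- Comparison: the chosen route has no competing ylide channel, its precursor 16 is assembled from three components in one step, and the 2'-hydroxyl stays unprotected because it is the activating group.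

Key step: step 10

Assumption: which antipode of the triazolium precatalyst gives (R)-18 on this new acceptor is settled in a pilot run. The precatalyst is (5aS,10bR)- or (5aR,10bS)-2-(pentafluorophenyl)-5a,10b-dihydro-4H,6H-indeno[2,1-b][1,2,4]triazolo[4,3-d][1,4]oxazin-2-ium tetrafluoroborate, and the steps are written for the antipode that leads to R. Quinone methide 17 is drawn as its E isomer.

## Route

Step 1
Reactants: 1 2-methoxyresorcinol (2-methoxybenzene-1,3-diol); 2 prenyl bromide (1-bromo-3-methylbut-2-ene)
Product: 3 2-methoxy-3-[(3-methylbut-2-en-1-yl)oxy]phenol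
Conditions: 2 (0.8 equiv), K2CO3 (1.0 equiv), acetone, rt to 50 °C
Reagents that add atoms: prenyl bromide (2), CC(C)=CCBr
Why: Williamson ether synthesis; the two hydroxyls of 1 are equivalent, so using the bromide as the limiting reagent should favour the mono-ether, and carbonate in acetone keeps C-prenylation of the ring low.

Step 2
Reactants: 3 2-methoxy-3-[(3-methylbut-2-en-1-yl)oxy]phenol
Product: 4 2-methoxy-1-(methoxymethoxy)-3-[(3-methylbut-2-en-1-yl)oxy]benzene
Conditions: MOMCl, i-Pr2NEt, CH2Cl2, 0 °C to rt
Reagents that add atoms: chloromethyl methyl ether (MOMCl), COCCl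
Why: Acetal-forming O-alkylation of the remaining phenol; the MOM ether ensures that only the oxygen destined to become the 4'-methoxy group is free after the rearrangement, and it tolerates the heat and the base of the next two steps.

Step 3
Reactants: 4 2-methoxy-1-(methoxymethoxy)-3-[(3-methylbut-2-en-1-yl)oxy]benzene
Product: 6 2-methoxy-3-(methoxymethoxy)-6-(2-methylbut-3-en-2-yl)phenol, via Claisen dienone 5 (not isolated)
Conditions: PhNEt2, 190 °C, sealed tube
Reagents that add atoms: none
Why: Aromatic Claisen rearrangement: the [3,3] shift moves the prenyl group with allylic inversion to the only unsubstituted carbon ortho to the ether oxygen, creating the quaternary C5'–C bond, and dienone 5 tautomerises to the phenol; the basic amine solvent suppresses acid-catalysed closure of the new phenol onto the alkene.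

Step 4
Reactants: 6 2-methoxy-3-(methoxymethoxy)-6-(2-methylbut-3-en-2-yl)phenol
Product: 7 2,3-dimethoxy-1-(methoxymethoxy)-4-(2-methylbut-3-en-2-yl)benzene
Conditions: MeI, K2CO3, DMF, rt to 40 °C
Reagents that add atoms: iodomethane, CI
Why: Williamson methylation of the phenoxide; the hydroxyl is flanked by a methoxy group and the quaternary carbon, but iodomethane is small enough for this position and the MOM acetal is inert to carbonate.

Step 5
Reactants: 7 2,3-dimethoxy-1-(methoxymethoxy)-4-(2-methylbut-3-en-2-yl)benzene
Product: 8 2,3-dimethoxy-4-(2-methylbut-3-en-2-yl)phenol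
Conditions: HCl (cat.), MeOH, 40 °C
Reagents that add atoms: none
Why: Acid-catalysed transacetalisation to methanol removes the MOM group; catalytic acid at mild temperature is chosen because the tert-allyl group para to the freed hydroxyl could be lost or shifted under stronger acid, and no hydroxyl stands ortho to the alkene that could cyclise onto it.

Step 6
Reactants: 9 2,4-dihydroxybenzaldehyde
Product: 10 2-hydroxy-4-[(triisopropylsilyl)oxy]benzaldehyde
Conditions: TIPSCl (1.05 equiv), imidazole, CH2Cl2, 0 °C
Reagents that add atoms: chlorotriisopropylsilane (TIPSCl), CC(C)[Si](Cl)(C(C)C)C(C)C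
Why: Regioselective silylation; the 2-hydroxyl is held in a hydrogen bond to the formyl group and is less acidic, so the bulky silyl chloride should go to O4 only.

Step 7
Reactants: 10 2-hydroxy-4-[(triisopropylsilyl)oxy]benzaldehyde
Product: 11 2-(prop-2-en-1-yloxy)-4-[(triisopropylsilyl)oxy]benzaldehyde
Conditions: allyl alcohol, PPh3, DIAD, THF, 0 °C to rt
Reagents that add atoms: allyl alcohol (prop-2-en-1-ol), C=CCO
Why: Mitsunobu etherification of the salicylaldehyde hydroxyl with a primary allylic alcohol; the neutral conditions are chosen because an aryl silyl ether para to a formyl group would be at risk under the hot carbonate of a conventional alkylation.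

Step 8
Reactants: 11 2-(prop-2-en-1-yloxy)-4-[(triisopropylsilyl)oxy]benzaldehyde
Product: 13 2-(2-oxoethoxy)-4-[(triisopropylsilyl)oxy]benzaldehyde, via ozonide 12 (not isolated)
Conditions: O3, CH2Cl2, −78 °C; then Me2S, −78 °C to rt
Reagents that add atoms: ozone, [O-][O+]=O
Why: Ozonolysis with reductive work-up cleaves the terminal alkene to the aryloxyacetaldehyde under neutral conditions; the aryl ring is deactivated by the formyl group, the silyl ether is inert, and the hydrate-prone dialdehyde 13 is used without storage.

Step 9
Reactants: 8 2,3-dimethoxy-4-(2-methylbut-3-en-2-yl)phenol; 13 2-(2-oxoethoxy)-4-[(triisopropylsilyl)oxy]benzaldehyde; 14 sodium p-toluenesulfinate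
Product: 16 2-{2-[2-hydroxy-3,4-dimethoxy-5-(2-methylbut-3-en-2-yl)phenyl]-2-[(4-methylphenyl)sulfonyl]ethoxy}-4-[(triisopropylsilyl)oxy]benzaldehyde (racemic), via benzylic alcohol 15 (not isolated)
Conditions: 14 (1.5 equiv), HCO2H/H2O/THF, rt
Reagents that add atoms: sodium p-toluenesulfinate (14), Cc1ccc(S(=O)[O-])cc1.[Na+]
Why: Three-component sulfonylalkylation of an electron-rich phenol (acid-mediated Friedel–Crafts hydroxyalkylation, then sulfinate capture of the benzylic cation, a Mannich-type condensation known for naphthols and oxygenated phenols): the aliphatic aldehyde of 13 is far more electrophilic than the doubly oxygen-donated aryl aldehyde, 8 reacts at its only free position ortho to the hydroxyl, and alcohol 15 ionises and is taken by sulfinate at sulfur to give the sulfone as the resting state. No stereocontrol is needed, since C3 becomes trigonal again in step 10.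

Step 10
Reactants: 16 2-{2-[2-hydroxy-3,4-dimethoxy-5-(2-methylbut-3-en-2-yl)phenyl]-2-[(4-methylphenyl)sulfonyl]ethoxy}-4-[(triisopropylsilyl)oxy]benzaldehyde (racemic)
Product: 18 (3R)-3-[2-hydroxy-3,4-dimethoxy-5-(2-methylbut-3-en-2-yl)phenyl]-7-[(triisopropylsilyl)oxy]-2,3-dihydro-4H-chromen-4-one, via ortho-quinone methide 17 (not isolated)
Conditions: aminoindanol-derived N-C6F5 triazolium tetrafluoroborate (20 mol%), K2CO3 (1.5 equiv), toluene, 0 °C to rt; pH 6 phosphate buffer
Reagents that add atoms: none
Why: Proposed new method: K2CO3 deprotonates the 2'-hydroxyl of 16 and the phenoxide expels p-toluenesulfinate in a 1,4-elimination to give the E ortho-quinone methide 17, an enone (C3=C1'–C2'=O) whose conjugate addition restores ring B; the same base frees the triazolylidene, which adds to the ring A aldehyde and after proton transfer gives the Breslow intermediate, whose C4 attacks C3 of 17, after which the tetrahedral adduct collapses to the C4 ketone and returns the carbene. The closest known reaction types are the carbene-catalysed intramolecular Stetter reaction of salicylaldehyde-tethered enoates, which gives 3-substituted chroman-4-ones over the same O1–C2–C3 tether, and the carbene-catalysed addition of aldehyde-derived acyl anions to quinone methides; an intramolecular Stetter closure onto an ortho-quinone methide formed in the flask goes beyond these. Ring C closes in a 6-exo-trig mode, the C3=C1' bond lying outside the new ring. C3 is set in the C–C bond-forming event itself, with no later protonation at carbon, and its configuration is controlled by the aminoindanol-derived catalyst, which shields one face of the Breslow intermediate and so selects the face of C3 that is attacked; the E geometry of 17 corresponds to that of the E enoates on which this catalyst class is effective. The step needs acyl-anion attack to outrun both the 1,5-hydrogen shift of 17 to the 2-hydroxystyryl ether and direct addition of the free carbene to C3; the five-atom tether, the reversible return of sulfinate to 17 (which keeps 16 as a reservoir and the standing concentration of 17 low) and the weakly nucleophilic N-C6F5 carbene all work in that direction. Erosion of C3 afterwards is limited because the product leaves the cycle as its 2'-phenoxide, which disfavours a second deprotonation at the adjacent C3, and because the base is a sparingly soluble carbonate in toluene.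

Step 11
Reactants: 18 (3R)-3-[2-hydroxy-3,4-dimethoxy-5-(2-methylbut-3-en-2-yl)phenyl]-7-[(triisopropylsilyl)oxy]-2,3-dihydro-4H-chromen-4-one
Product: 19 pervilleanone [(3R)-7-hydroxy-3-[2-hydroxy-3,4-dimethoxy-5-(2-methylbut-3-en-2-yl)phenyl]-2,3-dihydro-4H-chromen-4-one]
Conditions: TBAF, AcOH (1:1.5), THF, 0 °C
Reagents that add atoms: none
Why: Fluoride-mediated cleavage of the aryl silyl ether, which is activated by the para carbonyl; acetic acid buffers the fluoride and protonates the 7-phenoxide as it forms, so C3 is not exposed to base, and no strong acid is present that could dehydrate the 2'-hydroxy ketone to a pterocarpene.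

## Compound list

1 | 2-methoxyresorcinol (2-methoxybenzene-1,3-diol) | COc1c(O)cccc1O | starting material
2 | prenyl bromide (1-bromo-3-methylbut-2-ene) | CC(C)=CCBr | starting material
3 | 2-methoxy-3-[(3-methylbut-2-en-1-yl)oxy]phenol | COc1c(O)cccc1OCC=C(C)C | intermediate
4 | 2-methoxy-1-(methoxymethoxy)-3-[(3-methylbut-2-en-1-yl)oxy]benzene | COCOc1cccc(OCC=C(C)C)c1OC | intermediate
5 | 2-methoxy-3-(methoxymethoxy)-6-(2-methylbut-3-en-2-yl)cyclohexa-2,4-dien-1-one (Claisen dienone, racemic) | C=CC(C)(C)C1C=CC(OCOC)=C(OC)C1=O | intermediate (not isolated)
6 | 2-methoxy-3-(methoxymethoxy)-6-(2-methylbut-3-en-2-yl)phenol | C=CC(C)(C)c1ccc(OCOC)c(OC)c1O | intermediate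
7 | 2,3-dimethoxy-1-(methoxymethoxy)-4-(2-methylbut-3-en-2-yl)benzene | C=CC(C)(C)c1ccc(OCOC)c(OC)c1OC | intermediate
8 | 2,3-dimethoxy-4-(2-methylbut-3-en-2-yl)phenol | C=CC(C)(C)c1ccc(O)c(OC)c1OC | intermediate
9 | 2,4-dihydroxybenzaldehyde | O=Cc1ccc(O)cc1O | starting material
10 | 2-hydroxy-4-[(triisopropylsilyl)oxy]benzaldehyde | O=Cc1ccc(O[Si](C(C)C)(C(C)C)C(C)C)cc1O | intermediate
11 | 2-(prop-2-en-1-yloxy)-4-[(triisopropylsilyl)oxy]benzaldehyde | C=CCOc1cc(O[Si](C(C)C)(C(C)C)C(C)C)ccc1C=O | intermediate
12 | 3-{[2-formyl-5-(triisopropylsilyloxy)phenoxy]methyl}-1,2,4-trioxolane (ozonide, racemic) | O=Cc1ccc(O[Si](C(C)C)(C(C)C)C(C)C)cc1OCC1OCOO1 | intermediate (not isolated)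
13 | 2-(2-oxoethoxy)-4-[(triisopropylsilyl)oxy]benzaldehyde | O=CCOc1cc(O[Si](C(C)C)(C(C)C)C(C)C)ccc1C=O | intermediate
14 | sodium p-toluenesulfinate | Cc1ccc(S(=O)[O-])cc1.[Na+] | starting material
15 | 2-{2-hydroxy-2-[2-hydroxy-3,4-dimethoxy-5-(2-methylbut-3-en-2-yl)phenyl]ethoxy}-4-[(triisopropylsilyl)oxy]benzaldehyde (racemic) | O=Cc1ccc(O[Si](C(C)C)(C(C)C)C(C)C)cc1OCC(O)c1cc(C(C)(C)C=C)c(OC)c(OC)c1O | intermediate (not isolated)
16 | 2-{2-[2-hydroxy-3,4-dimethoxy-5-(2-methylbut-3-en-2-yl)phenyl]-2-[(4-methylphenyl)sulfonyl]ethoxy}-4-[(triisopropylsilyl)oxy]benzaldehyde (racemic) | O=Cc1ccc(O[Si](C(C)C)(C(C)C)C(C)C)cc1OCC(c1cc(C(C)(C)C=C)c(OC)c(OC)c1O)S(=O)(=O)c1ccc(C)cc1 | intermediate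
17 | 2-{(2E)-2-[4,5-dimethoxy-3-(2-methylbut-3-en-2-yl)-6-oxocyclohexa-2,4-dien-1-ylidene]ethoxy}-4-[(triisopropylsilyl)oxy]benzaldehyde (ortho-quinone methide) | O=Cc1ccc(O[Si](C(C)C)(C(C)C)C(C)C)cc1OC/C=C1\C=C(C(C)(C)C=C)C(OC)=C(OC)C1=O | intermediate (not isolated)
18 | (3R)-3-[2-hydroxy-3,4-dimethoxy-5-(2-methylbut-3-en-2-yl)phenyl]-7-[(triisopropylsilyl)oxy]-2,3-dihydro-4H-chromen-4-one | C=CC(C)(C)c1cc([C@@H]2COc3cc(O[Si](C(C)C)(C(C)C)C(C)C)ccc3C2=O)c(O)c(OC)c1OC | intermediate
19 | pervilleanone [(3R)-7-hydroxy-3-[2-hydroxy-3,4-dimethoxy-5-(2-methylbut-3-en-2-yl)phenyl]-2,3-dihydro-4H-chromen-4-one] | C=CC(C)(C)c1cc([C@@H]2COc3cc(O)ccc3C2=O)c(O)c(OC)c1OC | target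

## Step count and least certain steps

Total step count: 11. Longest linear sequence: 8 steps (steps 1 to 5, then 9, 10 and 11, from 1).

**Step 10 (key step).**
- What may go wrong: the quinone methide may tautomerise by a 1,5-hydrogen shift from C2 to the 2'-oxygen before the acyl anion arrives, since that shift is intramolecular and also restores ring B. The free carbene may add to C3 and be held there as a phenoxide–azolium adduct. The extra substituent that ring B places on the acceptor may reduce facial discrimination. C3, once formed, may lose configuration by enolisation in the basic medium.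
- Fallback (known chemistry): it sets out from 7 and comes back to the route at 19. Lithiation of 7 ortho to its MOM ether (n-BuLi, THF, 0 °C) and quenching with 2-isopropoxy-4,4,5,5-tetramethyl-1,3,2-dioxaborolane should give the aryl boronate F1. In parallel, commercial 2,4-dihydroxyacetophenone is MOM-protected at O4 to 1-[2-hydroxy-4-(methoxymethoxy)phenyl]ethan-1-one F2, condensed with N,N-dimethylformamide dimethyl acetal to the enaminone F3, and cyclised with I2 to 3-iodo-7-(methoxymethoxy)chromen-4-one F4. Suzuki–Miyaura coupling of F1 with F4 (Pd(dppf)Cl2, K3PO4, dioxane/H2O) should give the isoflavone F5. Transfer hydrogenation of F5 with the antipode of RuCl(p-cymene)(TsDPEN) that delivers 3R, in HCO2H/Et3N, reduces C2=C3 and then C4=O with dynamic kinetic resolution at C3, giving the cis-(3R,4R)-isoflavan-4-ol F6. Dess–Martin oxidation returns the ketone as the (R)-isoflavanone F7 without base. Removal of both MOM ethers with TMSOTf/2,2'-bipyridyl followed by water gives 19.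

**Step 9.**
- What may go wrong: competing condensation at the aryl aldehyde of 13; over-arylation, in which a second molecule of 8 displaces sulfinate from the product; loss of a proton from the benzylic cation toward the enol ether; acid-induced loss of the tert-allyl group from 8.
- Fallback: it sets out from 11 and 7 and comes back at 16. The formyl group of 11 is masked with ethylene glycol and catalytic acid as 2-[2-(prop-2-en-1-yloxy)-4-(triisopropylsilyloxy)phenyl]-1,3-dioxolane F8, and ozonolysis gives the mono-aldehyde F9. Compound 7 is lithiated ortho to its MOM ether (n-BuLi, THF, 0 °C) and the aryllithium is added to F9 at −78 °C to give the secondary alcohol F10. In F10 ring B is bound through the intended carbon by construction, and only one aldehyde was ever free. Treatment of F10 with 14 and aqueous HCl in THF should remove the dioxolane and the MOM ether and exchange the benzylic hydroxyl for the sulfonyl group, giving 16.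

**Step 3.**
- What may go wrong: on prolonged heating the ortho-(tert-allyl)phenol may rearrange further (abnormal Claisen shift of the side chain) or close onto its alkene to a dihydrobenzofuran, and some migration toward the para position through the blocked ortho carbon is possible.
- Fallback: it sets out from 4 and comes back at 6. The rearrangement is run in acetic anhydride with NaOAc so that the phenol is intercepted as it forms and never sits free in the hot medium, giving the aryl acetate F11. Methanolysis with K2CO3 in MeOH at rt then releases 6.

**Step 8.**
- What may go wrong: over-oxidation of the aryl aldehyde or of the oxygenated ring by ozone, and hydration or oligomerisation of the aryloxyacetaldehyde during isolation.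
- Fallback: it sets out from 10 and comes back at 13. Mitsunobu etherification of 10 with 2,2-diethoxyethanol installs the arm already at the aldehyde oxidation level as the diethyl acetal F12, and mild aqueous acid (TFA/H2O/CHCl3, 0 °C) releases 13 just before use, so no oxidant is needed.

## Further compounds

F1 | step 10 | 2-[2-(methoxymethoxy)-3,4-dimethoxy-5-(2-methylbut-3-en-2-yl)phenyl]-4,4,5,5-tetramethyl-1,3,2-dioxaborolane | C=CC(C)(C)c1cc(B2OC(C)(C)C(C)(C)O2)c(OCOC)c(OC)c1OC
F2 | step 10 | 1-[2-hydroxy-4-(methoxymethoxy)phenyl]ethan-1-one | CC(=O)c1ccc(OCOC)cc1O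
F3 | step 10 | (2E)-3-(dimethylamino)-1-[2-hydroxy-4-(methoxymethoxy)phenyl]prop-2-en-1-one | CN(C)/C=C/C(=O)c1ccc(OCOC)cc1O
F4 | step 10 | 3-iodo-7-(methoxymethoxy)-4H-chromen-4-one | COCOc1ccc2c(c1)occ(I)c2=O
F5 | step 10 | 7-(methoxymethoxy)-3-[2-(methoxymethoxy)-3,4-dimethoxy-5-(2-methylbut-3-en-2-yl)phenyl]-4H-chromen-4-one | C=CC(C)(C)c1cc(-c2coc3cc(OCOC)ccc3c2=O)c(OCOC)c(OC)c1OC
F6 | step 10 | (3R,4R)-7-(methoxymethoxy)-3-[2-(methoxymethoxy)-3,4-dimethoxy-5-(2-methylbut-3-en-2-yl)phenyl]-3,4-dihydro-2H-chromen-4-ol | C=CC(C)(C)c1cc([C@@H]2COc3cc(OCOC)ccc3[C@@H]2O)c(OCOC)c(OC)c1OC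
F7 | step 10 | (3R)-7-(methoxymethoxy)-3-[2-(methoxymethoxy)-3,4-dimethoxy-5-(2-methylbut-3-en-2-yl)phenyl]-2,3-dihydro-4H-chromen-4-one | C=CC(C)(C)c1cc([C@@H]2COc3cc(OCOC)ccc3C2=O)c(OCOC)c(OC)c1OC
F8 | step 9 | 2-[2-(prop-2-en-1-yloxy)-4-(triisopropylsilyloxy)phenyl]-1,3-dioxolane | C=CCOc1cc(O[Si](C(C)C)(C(C)C)C(C)C)ccc1C1OCCO1
F9 | step 9 | 2-[2-(1,3-dioxolan-2-yl)-5-(triisopropylsilyloxy)phenoxy]acetaldehyde | O=CCOc1cc(O[Si](C(C)C)(C(C)C)C(C)C)ccc1C1OCCO1
F10 | step 9 | 2-[2-(1,3-dioxolan-2-yl)-5-(triisopropylsilyloxy)phenoxy]-1-[2-(methoxymethoxy)-3,4-dimethoxy-5-(2-methylbut-3-en-2-yl)phenyl]ethan-1-ol (racemic) | C=CC(C)(C)c1cc(C(O)COc2cc(O[Si](C(C)C)(C(C)C)C(C)C)ccc2C2OCCO2)c(OCOC)c(OC)c1OC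
F11 | step 3 | 2-methoxy-3-(methoxymethoxy)-6-(2-methylbut-3-en-2-yl)phenyl acetate | C=CC(C)(C)c1ccc(OCOC)c(OC)c1OC(C)=O
F12 | step 8 | 2-(2,2-diethoxyethoxy)-4-[(triisopropylsilyl)oxy]benzaldehyde | CCOC(COc1cc(O[Si](C(C)C)(C(C)C)C(C)C)ccc1C=O)OCC
A1 | alternative 1 | 5-chloro-7,2'-bis(methoxymethoxy)-3',4'-dimethoxy-5'-(2-methylbut-3-en-2-yl)isoflavone | C=CC(C)(C)c1cc(-c2coc3cc(OCOC)cc(Cl)c3c2=O)c(OCOC)c(OC)c1OC
A2 | alternative 1 | (2E)-3-methoxy-2-[2-(methoxymethoxy)-3,4-dimethoxy-5-(2-methylbut-3-en-2-yl)phenyl]prop-2-enoic acid | CO/C=C(/C(=O)O)c1cc(C(C)(C)C=C)c(OC)c(OC)c1OCOC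
A3 | alternative 1 | 3-chloro-5-(methoxymethoxy)-2-(trimethylsilyl)phenyl trifluoromethanesulfonate | COCOc1cc(Cl)c([Si](C)(C)C)c(OS(=O)(=O)C(F)(F)F)c1
A4 | alternative 2 | 2-methoxy-6-(2-methylbut-3-en-2-yl)-3-(triisopropylsilyloxy)phenol | C=CC(C)(C)c1ccc(O[Si](C(C)C)(C(C)C)C(C)C)c(OC)c1O
A5 | alternative 2 | (4-bromo-2-methoxyphenoxy)triisopropylsilane | COc1cc(Br)ccc1O[Si](C(C)C)(C(C)C)C(C)C
A6 | alternative 2 | prenylmagnesium chloride | CC(C)=CC[Mg]Cl
A7 | alternative 3 | (R)-7,2'-bis-O-(triisopropylsilyl)pervilleanone | C=CC(C)(C)c1cc([C@@H]2COc3cc(O[Si](C(C)C)(C(C)C)C(C)C)ccc3C2=O)c(O[Si](C(C)C)(C(C)C)C(C)C)c(OC)c1OC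
A8 | alternative 3 | 2-diazo-2-[3,4-dimethoxy-5-(2-methylbut-3-en-2-yl)-2-(triisopropylsilyloxy)phenyl]-1-[2-methoxy-4-(triisopropylsilyloxy)phenyl]ethan-1-one | COc1cc(O[Si](C(C)C)(C(C)C)C(C)C)ccc1C(=O)C(=[N+]=[N-])c1cc(C(C)(C)C=C)c(OC)c(OC)c1O[Si](C(C)C)(C(C)C)C(C)C
A9 | alternative 3 | Rh2(S-PTTL)4, dirhodium tetrakis[N-phthaloyl-(S)-tert-leucinate] | [Rh+2].[Rh+2].CC(C)(C)[C@H](N1C(=O)c2ccccc2C1=O)C(=O)[O-].CC(C)(C)[C@H](N1C(=O)c2ccccc2C1=O)C(=O)[O-].CC(C)(C)[C@H](N1C(=O)c2ccccc2C1=O)C(=O)[O-].CC(C)(C)[C@H](N1C(=O)c2ccccc2C1=O)C(=O)[O-]
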